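## Retrosynthetic overview

1. The C(aryl)–C1 bond is made last. A radical-pair O→C 1,3-shift (photo-Claisen) contracts the 18-membered aryl allyl ether macrolactone 23 to the 16-membered macrolide 25 (key step).
2. 23 comes from Shi epoxidation of diene macrocycle 22, which is closed at C9–C10 by a nickel-mediated alkyl-radical/alkenyl coupling of seco-ester 20.
3. 20 comes from asymmetric bromoesterification (C14–Br, C15–O) of iodo-diene 15 with acid 19. 19 comes from Mitsunobu coupling of allylic alcohol 11 with 4-iodophenol, then Mg/CO2.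
4. 11 comes from an enantioselective bromonium cyclisation of keto ester 7 (sets C6 and C7), then enol triflate/Me2CuLi and i-Bu2AlH.
5. Ring order: cyclohexene (step 4), 18-membered ether macrocycle (step 13), oxirane (step 14), 16-membered macrolide (step 15).

Assumption: locants C1–C15 follow the diterpenoid chain (C1 = benzylic CH2, C2=C3 = ring alkene, C6 = ring CHBr, C7 = quaternary carbon, C10/C11 = oxirane, C14 = CHBr, C15 = CMe2–O); the target is (6S,7S,10S,11S,14R).

Assumption: one- and two-carbon feedstocks and methyl donors (Me3Al, formaldehyde, LiC≡CH, Me2CuLi, CO2) are entered as reagents that add atoms, not as numbered compounds.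

## Route

Step 1
Reactants: 1 but-3-yn-1-ol
Product: 3 (2E)-3-methylpent-2-ene-1,5-diol, via alkenylalane 2 (not isolated)
Conditions: Me3Al (3 equiv), Cp2ZrCl2 (25 mol %), CH2Cl2, 0 °C → rt; then n-BuLi, (CH2O)n, THF, −78 °C → rt; aq. KNaC4H4O6
Reagents that add atoms: trimethylaluminium, C[Al](C)C; paraformaldehyde (as formaldehyde), C=O
Why: Negishi zirconium-catalysed carboalumination adds Me and Al syn across the terminal alkyne with Me on the internal carbon, and the derived aluminate is hydroxymethylated with retention, so the E geometry of C6=C7 that later controls the C6/C7 relative configuration is fixed here.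

Step 2
Reactants: 3 (2E)-3-methylpent-2-ene-1,5-diol
Product: 4 (2E)-1,5-dichloro-3-methylpent-2-ene
Conditions: PPh3, NCS, CH2Cl2, 0 °C → rt
Reagents that add atoms: N-chlorosuccinimide, O=C1CCC(=O)N1Cl
Why: Appel-type deoxychlorination converts both primary alcohols to chlorides by SN2 at carbon, without allylic transposition or loss of E geometry.

Step 3
Reactants: 5 methyl acetoacetate; 4 (2E)-1,5-dichloro-3-methylpent-2-ene
Product: 7 methyl (6E)-9-chloro-7-methyl-3-oxonon-6-enoate, via acetoacetate dianion 6 (not isolated)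
Conditions: NaH, THF, 0 °C; n-BuLi, 0 °C; then 4, 0 °C → rt; aq. HCl
Reagents that add atoms: none
Why: Weiler γ-alkylation: the terminal carbanion of the acetoacetate dianion displaces the allylic chloride (SN2) far faster than the unactivated primary chloride.

Step 4
Reactants: 7 methyl (6E)-9-chloro-7-methyl-3-oxonon-6-enoate
Product: 8 methyl (2S,3S)-3-bromo-2-(2-chloroethyl)-2-methyl-6-oxocyclohexane-1-carboxylate (C1 epimers in equilibrium with the enol; this centre becomes sp2 in step 5)
Conditions: BINOL-derived chiral thiophosphoramide (10 mol %), DBDMH (0.55 equiv), toluene–CH2Cl2, −90 °C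
Reagents that add atoms: 1,3-dibromo-5,5-dimethylhydantoin (DBDMH), CC1(C)N(Br)C(=O)N(Br)C1=O
Why: Proposed new method: the sulfur Lewis base of the chiral catalyst transfers Br+ from DBDMH to one face of the only alkene, and the bromonium is opened at tertiary C7 by the enol carbon of the β-keto ester through a chair transition state (anti addition to the E-alkene places Br trans to the chloroethyl arm), which gives (2S,3S) with the appropriate catalyst enantiomer; closest known reaction type: thiophosphoramide/DBDMH-catalysed enantioselective bromonium polyene cyclisation with arene or phenol terminators, together with Lewis-acid and halonium cyclisations terminated by β-keto esters.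

Step 5
Reactants: 8 methyl (2S,3S)-3-bromo-2-(2-chloroethyl)-2-methyl-6-oxocyclohexane-1-carboxylate
Product: 9 methyl (5S,6S)-5-bromo-6-(2-chloroethyl)-6-methyl-2-{[(trifluoromethyl)sulfonyl]oxy}cyclohex-1-ene-1-carboxylate
Conditions: Tf2O, i-Pr2NEt, CH2Cl2, −78 °C
Reagents that add atoms: trifluoromethanesulfonic anhydride, O=S(=O)(OS(=O)(=O)C(F)(F)F)C(F)(F)F
Why: Enol triflation of a β-keto ester: only the doubly activated C–H between ketone and ester is removed by the amine base, so O-sulfonylation gives a single tetrasubstituted enol triflate and leaves both stereocentres untouched.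

Step 6
Reactants: 9 enol triflate
Product: 10 methyl (5S,6S)-5-bromo-6-(2-chloroethyl)-2,6-dimethylcyclohex-1-ene-1-carboxylate
Conditions: Me2CuLi (from MeLi, CuI), Et2O–THF, −78 → −40 °C; aq. NH4Cl
Reagents that add atoms: lithium dimethylcuprate, [Li+].C[Cu-]C
Why: Addition–elimination coupling of a Gilman cuprate with a β-triflyloxy enoate is fast at −78 °C, where the hindered secondary bromide and the primary chloride do not react; this installs the C3 methyl and the tetrasubstituted C2=C3 alkene.

Step 7
Reactants: 10 methyl (5S,6S)-5-bromo-6-(2-chloroethyl)-2,6-dimethylcyclohex-1-ene-1-carboxylate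
Product: 11 [(5S,6S)-5-bromo-6-(2-chloroethyl)-2,6-dimethylcyclohex-1-en-1-yl]methanol
Conditions: i-Bu2AlH (2.5 equiv), CH2Cl2, −78 → −20 °C; aq. KNaC4H4O6
Reagents that add atoms: none
Why: 1,2-Reduction of the enoate by i-Bu2AlH gives the primary allylic alcohol (C1–OH); alkyl halides are inert to the hydride at low temperature.

Step 8
Reactants: 12 5-bromo-2-methylpent-2-ene
Product: 13 6-methylhept-5-en-1-yne
Conditions: LiC≡CH·H2NCH2CH2NH2, DMSO, 10 °C → rt
Reagents that add atoms: lithium acetylide–ethylenediamine complex, [Li]C#C.NCCN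
Why: SN2 alkylation of lithium acetylide by the primary homoallylic bromide in DMSO.

Step 9
Reactants: 13 6-methylhept-5-en-1-yne
Product: 15 (1E)-1-iodo-2,6-dimethylhepta-1,5-diene, via alkenylalane 14 (not isolated)
Conditions: Me3Al (2 equiv), Cp2ZrCl2 (25 mol %), CH2Cl2, 0 °C → rt; then I2, THF, −30 °C; aq. NaHCO3
Reagents that add atoms: trimethylaluminium, C[Al](C)C; iodine, II
Why: Negishi carboalumination (syn Me–Al addition) followed by iodinolysis of the C–Al bond with retention gives the E-alkenyl iodide that fixes the C10=C11 geometry; the trisubstituted alkene is not carbometallated.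

Step 10
Reactants: 11 [(5S,6S)-5-bromo-6-(2-chloroethyl)-2,6-dimethylcyclohex-1-en-1-yl]methanol; 16 4-iodophenol
Product: 17 1-{[(5S,6S)-5-bromo-6-(2-chloroethyl)-2,6-dimethylcyclohex-1-en-1-yl]methoxy}-4-iodobenzene
Conditions: PPh3, DIAD, THF, 0 °C → rt
Reagents that add atoms: none
Why: Mitsunobu etherification: the phenol (pKa about 9) displaces the primary allylic oxyphosphonium by SN2 at C1 rather than at the hindered tertiary C3 terminus.

Step 11
Reactants: 17 aryl iodide ether
Product: 19 4-{[(5S,6S)-5-bromo-6-(2-chloroethyl)-2,6-dimethylcyclohex-1-en-1-yl]methoxy}benzoic acid, via arylmagnesium chloride 18 (not isolated)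
Conditions: i-PrMgCl·LiCl, THF, −15 → 0 °C; then CO2 (g), −15 °C → rt; aq. HCl
Reagents that add atoms: carbon dioxide, O=C=O
Why: Iodine–magnesium exchange with the turbo-Grignard reagent is selective for the aryl iodide over the alkyl bromide and chloride at or below 0 °C, and the arylmagnesium is carboxylated by CO2.

Step 12
Reactants: 19 benzoic acid; 15 (1E)-1-iodo-2,6-dimethylhepta-1,5-diene (3 equiv)
Product: 20 (3R,6E)-3-bromo-7-iodo-2,6-dimethylhept-6-en-2-yl 4-{[(5S,6S)-5-bromo-6-(2-chloroethyl)-2,6-dimethylcyclohex-1-en-1-yl]methoxy}benzoate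
Conditions: (DHQD)2PHAL [or (DHQ)2PHAL] (10 mol %), NBS (1.5 equiv), CHCl3–hexane, −30 °C
Reagents that add atoms: N-bromosuccinimide, O=C1CCC(=O)N1Br
Why: Catalytic asymmetric intermolecular bromoesterification: the bromonium forms on the electron-rich C14=C15 alkene (the alkenyl iodide is deactivated, the tetrasubstituted ring alkene is hindered and carries an allylic aryloxy group), the carboxylate opens it at tertiary C15 (Markovnikov, anti), and the ligand's facial preference sets 14R; the pseudo-enantiomeric ligand is chosen accordingly and any 14-epimer is a separable diastereomer.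

Step 13
Reactants: 20 seco-ester
Product: 22 18-membered aryl allyl ether macrolactone (6S,7S,10E,14R), via primary iodide 21 (not isolated)
Conditions: NaI (5 equiv), DMA, 60 °C; then syringe-pump addition to NiBr2·dme (30 mol %), 4,4′-di-tert-butyl-2,2′-bipyridine (30 mol %), TDAE [tetrakis(dimethylamino)ethylene] (2 equiv), DMA–MeCN, 40 °C, 2 mM
Reagents that add atoms: sodium iodide, [Na+].[I-] (its iodine is carried only by intermediate 21 and is lost again in the ring closure)
Why: Nickel-catalysed cross-electrophile (reductive) alkyl–alkenyl coupling run as a macrocyclisation: after Finkelstein exchange, zerovalent nickel inserts into the alkenyl iodide with retention, the primary alkyl radical formed from the iodide by halogen abstraction is captured at nickel, and reductive elimination closes the 18-membered ring at C9–C10 with the E-alkene intact, while the homogeneous reductant TDAE cannot reduce the two hindered secondary bromides.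

Step 14
Reactants: 22 diene macrocycle
Product: 23 (6S,7S,10S,11S,14R)-10,11-epoxide of 22
Conditions: ent-Shi ketone (L-fructose-derived 1,2:4,5-di-O-isopropylidene-β-L-erythro-2,3-hexodiulo-2,6-pyranose, 0.5 equiv), KHSO5 (as Oxone, 2KHSO5·KHSO4·K2SO4), K2CO3, Bu4NHSO4, MeCN–CH2(OMe)2–aq. Na2B4O7 buffer (pH 10.5), 0 °C
Reagents that add atoms: potassium peroxymonosulfate, [K+].[O-]S(=O)(=O)OO
Why: Shi asymmetric epoxidation: the chiral dioxirane reacts through the spiro transition state with the E-trisubstituted C10=C11 alkene to give the (10S,11S)-oxirane (the D-fructose-derived ketone would give 10R,11R), while the tetrasubstituted ring alkene is shielded by the quaternary centre and deactivated by its allylic aryloxy group.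

Step 15
Reactants: 23 epoxy ether macrocycle
Product: 25 target CNP0420597.1 (6S,7S,10S,11S,14R), via ortho-dienone 24 (not isolated)
Conditions: hν (254 nm, quartz), degassed MeCN, 0.5 mM, 15 °C, to about 70% conversion (recovered 23 recycled)
Reagents that add atoms: none
Why: Proposed new method: excitation of the 4-alkoxybenzoate chromophore homolyses the weak allylic O–C1 bond to a tethered phenoxyl/allyl radical pair that recombines at the ortho carbon through the primary allyl terminus C1 (the para position is blocked by the ester carbon and the tertiary C3 terminus is hindered), and dienone 24 tautomerises to the phenol, contracting the ring from 18 to 16 members without touching any stereocentre; closest known reaction type: the photo-Claisen rearrangement (radical-pair 1,3-shift) of aryl prenyl ethers to ortho-prenylphenols.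

## Compound list

1 | but-3-yn-1-ol | C#CCCO | starting material
2 | (E)-Me2Al–CH=C(Me)–CH2CH2–OAlMe2 (syn-carboalumination adduct as its aluminium alkoxide) | C[Al](C)OCC/C(C)=C/[Al](C)C | intermediate
3 | (2E)-3-methylpent-2-ene-1,5-diol | OCC/C(C)=C/CO | intermediate
4 | (2E)-1,5-dichloro-3-methylpent-2-ene | ClCC/C(C)=C/CCl | intermediate
5 | methyl acetoacetate (methyl 3-oxobutanoate) | CC(=O)CC(=O)OC | starting material
6 | methyl acetoacetate dianion (sodium lithium salt) | [Li+].[Na+].[CH2-]C(=O)[CH-]C(=O)OC | intermediate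
7 | methyl (6E)-9-chloro-7-methyl-3-oxonon-6-enoate | COC(=O)CC(=O)CC/C=C(\C)CCCl | intermediate
8 | methyl (2S,3S)-3-bromo-2-(2-chloroethyl)-2-methyl-6-oxocyclohexane-1-carboxylate (C1 epimers/enol, inconsequential) | ClCC[C@]1(C)[C@@H](Br)CCC(=O)C1C(=O)OC | intermediate
9 | methyl (5S,6S)-5-bromo-6-(2-chloroethyl)-6-methyl-2-{[(trifluoromethyl)sulfonyl]oxy}cyclohex-1-ene-1-carboxylate | ClCC[C@]1(C)[C@@H](Br)CCC(OS(=O)(=O)C(F)(F)F)=C1C(=O)OC | intermediate
10 | methyl (5S,6S)-5-bromo-6-(2-chloroethyl)-2,6-dimethylcyclohex-1-ene-1-carboxylate | ClCC[C@]1(C)[C@@H](Br)CCC(C)=C1C(=O)OC | intermediate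
11 | [(5S,6S)-5-bromo-6-(2-chloroethyl)-2,6-dimethylcyclohex-1-en-1-yl]methanol | ClCC[C@]1(C)[C@@H](Br)CCC(C)=C1CO | intermediate
12 | 5-bromo-2-methylpent-2-ene | CC(C)=CCCBr | starting material
13 | 6-methylhept-5-en-1-yne | CC(C)=CCCC#C | intermediate
14 | [(1E)-2,6-dimethylhepta-1,5-dien-1-yl]dimethylalumane | CC(C)=CCC/C(C)=C/[Al](C)C | intermediate
15 | (1E)-1-iodo-2,6-dimethylhepta-1,5-diene | CC(C)=CCC/C(C)=C/I | intermediate
16 | 4-iodophenol | Oc1ccc(I)cc1 | starting material
17 | 1-{[(5S,6S)-5-bromo-6-(2-chloroethyl)-2,6-dimethylcyclohex-1-en-1-yl]methoxy}-4-iodobenzene | ClCC[C@]1(C)[C@@H](Br)CCC(C)=C1COc1ccc(I)cc1 | intermediate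
18 | 4-{[(5S,6S)-5-bromo-6-(2-chloroethyl)-2,6-dimethylcyclohex-1-en-1-yl]methoxy}phenylmagnesium chloride (LiCl complex) | ClCC[C@]1(C)[C@@H](Br)CCC(C)=C1COc1ccc([Mg]Cl)cc1 | intermediate
19 | 4-{[(5S,6S)-5-bromo-6-(2-chloroethyl)-2,6-dimethylcyclohex-1-en-1-yl]methoxy}benzoic acid | ClCC[C@]1(C)[C@@H](Br)CCC(C)=C1COc1ccc(cc1)C(=O)O | intermediate
20 | (3R,6E)-3-bromo-7-iodo-2,6-dimethylhept-6-en-2-yl 4-{[(5S,6S)-5-bromo-6-(2-chloroethyl)-2,6-dimethylcyclohex-1-en-1-yl]methoxy}benzoate | ClCC[C@]1(C)[C@@H](Br)CCC(C)=C1COc1ccc(cc1)C(=O)OC(C)(C)[C@H](Br)CC/C(C)=C/I | intermediate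
21 | 2-iodoethyl analogue of 20 (C9–I in place of C9–Cl) | ICC[C@]1(C)[C@@H](Br)CCC(C)=C1COc1ccc(cc1)C(=O)OC(C)(C)[C@H](Br)CC/C(C)=C/I | intermediate
22 | 18-membered macrocycle (6S,7S,10E,14R): 4-oxybenzoate with the phenolic O bonded to C1 and the carboxyl esterified by O–C15; ring alkene C2=C3, E-alkene C10=C11, Br at C6 and C14 | CC1=C2COc3ccc(cc3)C(=O)OC(C)(C)[C@H](Br)CC/C(C)=C/CC[C@]2(C)[C@@H](Br)CC1 | intermediate
23 | (6S,7S,10S,11S,14R)-10,11-epoxide of 22 | CC1=C2COc3ccc(cc3)C(=O)OC(C)(C)[C@H](Br)CC[C@]3(C)O[C@H]3CC[C@]2(C)[C@@H](Br)CC1 | intermediate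
24 | ortho-dienone: 6-alkylcyclohexa-2,4-dien-1-one tautomer of 25 (new ring-carbon–C1 bond; configuration at the sp3 ring carbon is lost on tautomerisation) | CC1=C2CC3C=C(C=CC3=O)C(=O)OC(C)(C)[C@H](Br)CC[C@]3(C)O[C@H]3CC[C@]2(C)[C@@H](Br)CC1 | intermediate
25 | CNP0420597.1, 16-membered C-aryl macrolide (6S,7S,10S,11S,14R) | CC1=C2Cc3cc(ccc3O)C(=O)OC(C)(C)[C@H](Br)CC[C@]3(C)O[C@H]3CC[C@]2(C)[C@@H](Br)CC1 | target

## Step count and risks

Total steps: 15. Longest linear sequence: 13 (steps 1–7, then 10–15); steps 8–9 form the side branch.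

The three steps most likely to fail:

Step 4 (enantioselective bromocyclisation). The risks are α-bromination of the keto ester, kinetic O-cyclisation to an enol ether, and low or wrong-sense enantioselectivity; the sense of induction must be established experimentally and the antipodal catalyst used if needed. The fallback sets out from 5 (and uses 4) and comes back at 11. Compound 5 is transesterified with (−)-8-phenylmenthol (DMAP, toluene, reflux) to (−)-8-phenylmenthyl acetoacetate F1. Its dianion is alkylated with 4 to give the auxiliary keto ester F2. Cyclisation with the stoichiometric achiral bromonium donor Et2SBr·SbCl5Br (MeNO2, −25 °C) gives two diastereomeric trans-bromides, from which the (2S,3S)-bromo keto ester F3 is separated by chromatography or crystallisation; an O-cyclised enol ether, if formed, is isomerised with SnCl4. The enol triflate F4 and the methyl-cuprate product F5 follow as in steps 5 and 6, and i-Bu2AlH reduction of F5 gives 11 and returns the auxiliary. Stereocontrol then rests on separable diastereomers instead of catalyst control.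

Step 13 (nickel macrocyclisation). The risks are oligomerisation, halogen abstraction at the two secondary bromides, and nickel insertion into the allyl aryl ether. The fallback sets out from 20 and comes back at 22. Compound 20 is converted with NaI in acetone into iodide 21, now isolated. Zinc insertion (Zn dust, LiCl, THF, 25 °C) gives the primary alkylzinc iodide F6, which is added slowly to Pd(PPh3)4 in THF–NMP at 40 °C. This intramolecular Negishi coupling runs through a two-electron palladium cycle without a free alkyl radical and gives 22.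

Step 15 (photo-Claisen ring contraction). The risks are recombination at C3, disproportionation of the radical pair to a seco diene-phenol, and secondary photocyclisation of the ortho-allylphenol product, which is why the reaction is stopped at partial conversion. The fallback sets out from 22 and comes back at 25, using an ionic shift before the oxirane is in place. Montmorillonite K10 in CH2Cl2 at 0 °C converts 22, through an allyl cation/phenoxide ion pair, into the ortho-C-allyl phenol F7. Silylation (TBSCl, imidazole, DMF) gives the silyl ether F8, Shi epoxidation under the conditions of step 14 gives the epoxy silyl ether F9, and TBAF/AcOH in THF releases 25.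

## Further compounds

F1 | step 4 | (1R,2S,5R)-5-methyl-2-(2-phenylpropan-2-yl)cyclohexyl 3-oxobutanoate | CC(=O)CC(=O)O[C@@H]1C[C@H](C)CC[C@H]1C(C)(C)c1ccccc1
F2 | step 4 | (1R,2S,5R)-5-methyl-2-(2-phenylpropan-2-yl)cyclohexyl (6E)-9-chloro-7-methyl-3-oxonon-6-enoate | ClCC/C(C)=C/CCC(=O)CC(=O)O[C@@H]1C[C@H](C)CC[C@H]1C(C)(C)c1ccccc1
F3 | step 4 | (1R,2S,5R)-5-methyl-2-(2-phenylpropan-2-yl)cyclohexyl (2S,3S)-3-bromo-2-(2-chloroethyl)-2-methyl-6-oxocyclohexane-1-carboxylate | ClCC[C@]1(C)[C@@H](Br)CCC(=O)C1C(=O)O[C@@H]1C[C@H](C)CC[C@H]1C(C)(C)c1ccccc1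
F4 | step 4 | (1R,2S,5R)-5-methyl-2-(2-phenylpropan-2-yl)cyclohexyl (5S,6S)-5-bromo-6-(2-chloroethyl)-6-methyl-2-{[(trifluoromethyl)sulfonyl]oxy}cyclohex-1-ene-1-carboxylate | ClCC[C@]1(C)[C@@H](Br)CCC(OS(=O)(=O)C(F)(F)F)=C1C(=O)O[C@@H]1C[C@H](C)CC[C@H]1C(C)(C)c1ccccc1
F5 | step 4 | (1R,2S,5R)-5-methyl-2-(2-phenylpropan-2-yl)cyclohexyl (5S,6S)-5-bromo-6-(2-chloroethyl)-2,6-dimethylcyclohex-1-ene-1-carboxylate | ClCC[C@]1(C)[C@@H](Br)CCC(C)=C1C(=O)O[C@@H]1C[C@H](C)CC[C@H]1C(C)(C)c1ccccc1
F6 | step 13 | primary alkylzinc iodide of 21 (C9–ZnI) | I[Zn]CC[C@]1(C)[C@@H](Br)CCC(C)=C1COc1ccc(cc1)C(=O)OC(C)(C)[C@H](Br)CC/C(C)=C/I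
F7 | step 15 | 16-membered ortho-C-allyl phenol diene (6S,7S,10E,14R), the 10,11-deoxy alkene of 25 | CC1=C2Cc3cc(ccc3O)C(=O)OC(C)(C)[C@H](Br)CC/C(C)=C/CC[C@]2(C)[C@@H](Br)CC1
F8 | step 15 | tert-butyldimethylsilyl ether of F7 | CC1=C2Cc3cc(ccc3O[Si](C)(C)C(C)(C)C)C(=O)OC(C)(C)[C@H](Br)CC/C(C)=C/CC[C@]2(C)[C@@H](Br)CC1
F9 | step 15 | tert-butyldimethylsilyl ether of 25 | CC1=C2Cc3cc(ccc3O[Si](C)(C)C(C)(C)C)C(=O)OC(C)(C)[C@H](Br)CC[C@]3(C)O[C@H]3CC[C@]2(C)[C@@H](Br)CC1
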